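Readings and results stem from a simulated flask with made-up constants; scatter was added.

How much left-handed product this flask holds at 4.0 min, and how much if left far longer, I reckon from what the unspent left-handed substrate can still add to the readings.

- alder: left-handed substrate 1 mM; right-handed substrate 1 mM; reagent 2.5 mM (fed, over 4.0 s); the very flask that is asked about, followed so far
- flask: left-handed substrate 1.0 mM; reagent 2.50 mM (fed, over 4.0 s); right-handed substrate 1.0 mM; time 4.0 min

alder run (percent of the left-handed substrate and right-handed substrate together charged)

| time / s | left-handed product / % | left-handed substrate / % |
|---|---|---|
| 10.0 | 36.1 | 7.4 |
| 12.0 | 38.3 | 6.9 |
| 30.0 | 41.5 | 1.6 |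
| 80.0 | 42.0 | 0 |

(readings scatter by 0.5 percentage points)

1. left-handed product at 4.0 min, in percent of the left-handed substrate and right-handed substrate together charged
2. amount of left-handed product if the flask were left three thousand times as long, in percent of the left-handed substrate and right-handed substrate together charged

- reagent is single-handed; left-handed substrate and right-handed substrate are mirror images of each other, charged as a racemate, each of them at the stated concentration
- the numbers in the tables scatter with a standard deviation of 0.5 percentage points
- steps under discussion: reagent + left-handed substrate -> left-handed product; reagent + right-handed substrate -> right-handed product; left-handed substrate <-> achiral form; right-handed substrate <-> achiral form; achiral form -> waste; 2 reagent -> self-condensation product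
- the handed part of reagent does not stay in what it makes, so the products of the two hands are mirror images too

Taking first the main step, reagent with left-handed substrate, the product would reach 50.0 % of the substrate charged, since the 2.50 mM of reagent is more than the 2.00 mM of both hands, which makes substrate the limiting reagent by charge. Adding the other substrate steps, I read the cost from the alder run: at 80.0 s the left-handed product reads 42.0 %, 8 percentage points under that figure. Adding the remaining step, the reagent's own loss, I expect capture to fade, so I read it late: from 12.0 s to 30.0 s the product gains 3.2 points while the left-handed substrate loses 5.3 points. These readings give the capture share φ, the left-handed product gained per left-handed substrate lost over that span, 0.604, and I reckon only the correction, φ times the left-handed substrate remaining. From 30.0 s that predicts 42.5 %; from 80.0 s, with 0 % read, it adds nothing, and a substrate hidden in the scatter would add 0.3 points. I commit to 42.0 % for both questions, the route from the earlier reading lying 0.50 points higher.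

The forecast stands above my figure, at 42.2 % and 42.4 %: “None of the listed steps consumes product, so it should simply stay.”

The flask gives 42.0 % and 42.0 %.

    reagent + left-handed substrate → left-handed product (k = 240 M⁻¹ s⁻¹)
    reagent + right-handed substrate → right-handed product (k = 110 M⁻¹ s⁻¹)
    left-handed substrate ⇌ achiral form (K = 0.390, k = 0.330 s⁻¹)
    right-handed substrate ⇌ achiral form (K = 0.390, k = 0.330 s⁻¹)
    achiral form → waste (k = 0.320 s⁻¹)
    2 reagent → self-condensation product (k = 62.0 M⁻¹ s⁻¹)

In this flask at 2.00 min the 0.00927 % of left-handed substrate allows 0.0056 points more by φ as read. In this flask the turning of achiral form into waste has done half of its turnover by 0.0986 min, far earlier than 4.0 min, and over the second half of the time no substrate, intermediate or product share changes by more than 0.019 points. In the neighbour flask with 4.2 mM of reagent, φ times the 0 % of left-handed substrate left at the end adds 0 points, and that flask's computed left-handed product stands at 47.0 %.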